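## Retrosynthetic overview

- Numbering is that of the eremophilanes: ring A = C1–C5 and C10, ring B = C5–C10, C14 = methyl on C5, C15 = methyl on C4, C11 = carbinol carbon, β = the face of C14. The ester is made last, by Mitsunobu inversion of the 3β-alcohol with (Z)-2-methyl-3-(methylsulfanyl)acrylic acid.
- The ring B dienone comes from the cycloadduct of a 2-methoxy-p-benzoquinone: C9=O becomes an enol triflate and then C9–H (C9=C10); C6=O and C8–OMe undergo a Stork–Danheiser transposition (C8=O, C6=C7).
- Ring A comes from a Diels–Alder reaction of the quinone C5(Me)=C10(H) bond with 4-silyloxy-2H-thiopyran, which forms C1–C10 and C4–C5. The ring sulfur of the diene remains as a temporary C15–S–C1 bridge, which Raney Ni cuts to give the C4 methyl and C1H2.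
- Enabling feature: C15 and C1 carry only hydrogen and lie 1,4 across ring A, so one sulfur atom can tie them. The "inside" methyl needed for the cis C14/C15 pair thereby becomes part of a reactive cyclic diene, and the C5-quaternary 2,5-cyclohexadienone of ring B maps onto a quinone with one free double bond.
- Ring order: ring B is present from the first step (arene, then quinone). Ring A is closed in the key step together with the temporary thia-bridged ring, which is opened two steps later.

Key step: step 6

Assumption: step 6 is written for the enantiomer of the binaphthol ligand that gives the drawn adduct.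

## Route

Step 1
Reactants: 1 1,2,4-trimethoxy-5-methylbenzene
Product: 3 2-(2,3,6-trimethoxy-5-methylphenyl)propan-2-ol, via aryllithium 2 (not isolated)
Conditions: n-BuLi, TMEDA, THF, 0 °C; acetone, −78 °C → rt; aq NH4Cl
Reagents that add atoms: acetone CC(C)=O
Why: Directed ortho-metalation should occur at the ring position flanked by two methoxy groups, and 1,2-addition of the aryllithium to acetone gives the tertiary alcohol without creating a stereocenter.

Step 2
Reactants: 3 2-(2,3,6-trimethoxy-5-methylphenyl)propan-2-ol
Product: 4 3-(2-hydroxypropan-2-yl)-2-methoxy-5-methyl-1,4-benzoquinone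
Conditions: (NH4)2Ce(NO3)6, MeCN/H2O, 0 °C
Reagents that add atoms: water O
Why: Oxidative demethylation should convert the para-disposed methoxy pair into the p-quinone and leave the third methoxy group as the vinylogous ester that later deactivates its own double bond and steers the cycloaddition.

Step 3
Reactants: 4 3-(2-hydroxypropan-2-yl)-2-methoxy-5-methyl-1,4-benzoquinone
Product: 5 2-methoxy-5-methyl-3-[2-(triethylsilyloxy)propan-2-yl]-1,4-benzoquinone
Conditions: Et3SiOTf, 2,6-lutidine, CH2Cl2, −78 → 0 °C
Reagents that add atoms: triethylsilyl trifluoromethanesulfonate CC[Si](CC)(CC)OS(=O)(=O)C(F)(F)F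
Why: Silyl triflate silylation of the tertiary alcohol removes the proton that would bind the titanium catalyst and makes the carbinol oxygen a poor leaving group for the acidic transposition in step 11.

Step 4
Reactants: 6 tetrahydro-4H-thiopyran-4-one
Product: 8 2,3-dihydro-4H-thiopyran-4-one, via chlorosulfide 7 (not isolated)
Conditions: NCS (1 equiv), pyridine, CH2Cl2, 0 °C → rt
Reagents that add atoms: none
Why: Pummerer-type α-chlorination of the sulfide followed by pyridine-mediated dehydrochlorination is an established dehydrogenation of thian-4-one to the vinylogous thioester.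

Step 5
Reactants: 8 2,3-dihydro-4H-thiopyran-4-one
Product: 9 4-(tert-butyldimethylsilyloxy)-2H-thiopyran
Conditions: t-BuMe2SiOTf, Et3N, Et2O, 0 °C
Reagents that add atoms: tert-butyldimethylsilyl trifluoromethanesulfonate CC(C)(C)[Si](C)(C)OS(=O)(=O)C(F)(F)F
Why: Soft enolisation (silyl triflate and amine) at the only α-methylene gives the cisoid 1-thio-3-silyloxy diene locked in the ring.

Step 6
Reactants: 5 2-methoxy-5-methyl-3-[2-(triethylsilyloxy)propan-2-yl]-1,4-benzoquinone; 9 4-(tert-butyldimethylsilyloxy)-2H-thiopyran
Product: 10 endo cycloadduct: cis-fused tricyclic enedione with a C2=C3 silyl enol ether and a β-face C15H2–S–C1 bridge in ring A (2-thiabicyclo[2.2.2]oct-5-ene); ring B C6=O, C7–C(CH3)2OSiEt3, C7=C8, C8–OCH3, C9=O; C14 and C10–H β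
Conditions: BINOL·TiCl2 (cat., from TiCl2(Oi-Pr)2 and whichever BINOL enantiomer delivers the drawn configuration, 4 Å MS), CH2Cl2/toluene, −40 → −20 °C
Reagents that add atoms: none
Why: A concerted but asynchronous normal-demand [4+2] cycloaddition joins the electron-rich cisoid diene of 9 to the C5=C10 bond of quinone 5, whose C9 carbonyl and neighbouring methoxy oxygen are chelated by the chiral titanium Lewis acid; the closest known reaction types are the BINOL–TiCl2-catalysed enantioselective Diels–Alder reaction of 2-methoxy-p-benzoquinones with silyloxydienes and the cycloadditions of silyloxy-2H-thiopyrans used as cis-diene equivalents. Ring A is closed by intermolecular suprafacial–suprafacial [4+2] addition (C1–C10 and C4–C5 formed on one face of each partner), which also turns the thiopyran ring into the temporary CH2–S bridge of a 2-thiabicyclo[2.2.2]octene. C5 (absolute) is set by the quinone face left open by the binaphtholate; C4 is set relative to C5 because the future C15 is tied to C1 through sulfur and must sit in the inside position of the diene, so the endo transition state places C15 and C14 on the same face of ring A (cis); C10 (cis fusion) and C1 are stereocenters only transiently. The step needs site selectivity (C7=C8 is tetrasubstituted and deactivated as a vinylogous ester, so only C5=C10 reacts), regioselectivity (the nucleophilic diene terminus, β to the silyloxy group and remote from sulfur, bonds to C5, the β-carbon of the chelated C9 carbonyl, both donors acting in the same sense), endo selectivity (usual for a cyclic diene and a quinone) and facial selectivity (catalyst).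

Step 7
Reactants: 10 endo cycloadduct
Product: 11 C3 ethylene ketal (1,3-dioxolane) of the thia-bridged enedione, otherwise as 10
Conditions: HOCH2CH2OH, camphorsulfonic acid (cat.), CH2Cl2, 0 °C → rt
Reagents that add atoms: ethylene glycol OCCO
Why: Acid-catalysed transketalisation (C-protonation of the silyl enol ether and capture of the oxocarbenium ion by the diol, far faster than cleavage of the hindered tertiary silyl ether) masks the C3 ketone, so that only C10–H is enolisable in step 9 and neither C–S bond is allylic in step 8.

Step 8
Reactants: 11 C3 ethylene ketal of the thia-bridged enedione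
Product: 12 8-methoxy-11-(triethylsilyloxy)eremophil-7-ene-6,9-dione 3-ethylene ketal (4β,5β-dimethyl, 10β-H)
Conditions: Raney Ni (W-2, aged in acetone), acetone/THF, rt
Reagents that add atoms: none
Why: Raney nickel desulfurisation should cleave both C–S bonds of the thiane ketal, turning the bridge CH2 into the C4 methyl and C1 into a methylene without touching C4 or C5, so the cis-vicinal dimethyl pair is revealed with retention, and acetone-aged nickel should spare the enedione.

Step 9
Reactants: 12 8-methoxy-11-(triethylsilyloxy)eremophil-7-ene-6,9-dione 3-ethylene ketal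
Product: 14 8-methoxy-6-oxo-11-(triethylsilyloxy)eremophila-7,9-dien-9-yl trifluoromethanesulfonate 3-ethylene ketal, via potassium enolate 13 (not isolated)
Conditions: KN(SiMe3)2, THF, −78 °C; PhNTf2, −78 → 0 °C
Reagents that add atoms: N-phenylbis(trifluoromethanesulfonimide) O=S(=O)(N(c1ccccc1)S(=O)(=O)C(F)(F)F)C(F)(F)F
Why: Deprotonation at the only enolisable position (ring-fusion C10–H next to the C9 carbonyl, the C6 carbonyl having no α-hydrogen) and O-sulfonylation give the enol triflate, deliberately erasing the C10 stereocenter.

Step 10
Reactants: 14 enol triflate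
Product: 15 8-methoxy-11-(triethylsilyloxy)eremophila-7,9-dien-6-one 3-ethylene ketal
Conditions: Pd(OAc)2 (cat.), PPh3, HCO2H, n-Bu3N, DMF, 60 °C
Reagents that add atoms: none
Why: Palladium-catalysed formate reduction of the enol triflate (oxidative addition to zerovalent palladium, formate exchange, decarboxylation, reductive elimination) replaces the C9 oxygen by hydrogen and leaves the C9=C10 double bond of the target.

Step 11
Reactants: 15 8-methoxy-11-(triethylsilyloxy)eremophila-7,9-dien-6-one 3-ethylene ketal
Product: 18 (4R,5R)-11-hydroxyeremophila-6,9-diene-3,8-dione, via allylic alcohol 16 (not isolated), via dienone ketal 17 (not isolated)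
Conditions: i-Bu2AlH, CH2Cl2, −78 → −20 °C; then 1 M HCl, THF, 0 °C → rt
Reagents that add atoms: water O
Why: In a Stork–Danheiser transposition, 1,2-reduction of the vinylogous ester carbonyl (C6, new carbinol center uncontrolled and then lost) and acid-promoted loss of that hydroxyl through the methoxy-stabilised cation give the C8 ketone and the C6=C7 bond, after which the same aqueous acid removes the dioxolane and the silyl group, while C4, now α to a ketone, already carries the thermodynamically preferred equatorial methyl and should not be scrambled.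

Step 12
Reactants: 18 (4R,5R)-11-hydroxyeremophila-6,9-diene-3,8-dione
Product: 19 (3S,4R,5R)-3,11-dihydroxyeremophila-6,9-dien-8-one (3β-OH, axial)
Conditions: LiBH(s-Bu)3 (2.2 equiv), THF, −78 °C; aq NH4Cl (no peroxide)
Reagents that add atoms: none
Why: Bulky-hydride (Selectride) reduction of the saturated C3 ketone should outpace attack on the hindered cross-conjugated dienone and proceed by equatorial approach from the face opposite the axial C14 methyl, giving the axial alcohol cis to both methyl groups.

Step 13
Reactants: 20 prop-2-yn-1-ol
Product: 22 (Z)-3-iodo-2-methylprop-2-en-1-ol, via vinylmagnesium alkoxide 21 (not isolated)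
Conditions: MeMgBr (2.5 equiv), CuI (cat.), Et2O, −10 °C → rt; I2, −50 → 0 °C
Reagents that add atoms: methylmagnesium bromide C[Mg]Br; iodine II
Why: Alkoxide-directed, copper-catalysed anti-carbomagnesiation of the alkyne followed by iodinolysis of the chelated vinylmagnesium places iodine cis to the CH2OH group.

Step 14
Reactants: 22 (Z)-3-iodo-2-methylprop-2-en-1-ol
Product: 23 (Z)-3-iodo-2-methylprop-2-enoic acid
Conditions: TEMPO (cat.), PhI(OAc)2, MeCN/H2O, rt
Reagents that add atoms: water O
Why: Oxoammonium (TEMPO) oxidation in aqueous acetonitrile takes the allylic alcohol through the aldehyde hydrate to the acid without touching the vinyl iodide or its geometry.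

Step 15
Reactants: 23 (Z)-3-iodo-2-methylprop-2-enoic acid
Product: 24 (Z)-2-methyl-3-(methylsulfanyl)prop-2-enoic acid
Conditions: NaSMe (2.5 equiv), DMF, 0 → 40 °C; then 1 M HCl
Reagents that add atoms: sodium methanethiolate C[S-].[Na+]
Why: Nucleophilic vinylic substitution (addition–elimination) on a β-haloacrylate by a thiolate proceeds with retention, so sulfur should end cis to the carboxyl group.

Step 16
Reactants: 19 (3S,4R,5R)-3,11-dihydroxyeremophila-6,9-dien-8-one; 24 (Z)-2-methyl-3-(methylsulfanyl)prop-2-enoic acid
Product: 25 (3R,4R,5R)-11-hydroxy-8-oxoeremophila-6,9-dien-3-yl (Z)-2-methyl-3-(methylsulfanyl)prop-2-enoate (CNP0150028.1)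
Conditions: PPh3, DIAD, toluene, 0 °C → rt
Reagents that add atoms: none
Why: In the Mitsunobu esterification the carboxylate displaces the axial C3 oxyphosphonium group by SN2 attack from the unhindered α face, inverting C3 to the equatorial (3R) ester, while the tertiary alcohol is inert under these conditions.

## Compound list

1 | 1,2,4-trimethoxy-5-methylbenzene | COc1cc(OC)c(C)cc1OC | starting material
2 | (2,3,6-trimethoxy-5-methylphenyl)lithium | COc1c([Li])c(OC)c(C)cc1OC | intermediate (not isolated)
3 | 2-(2,3,6-trimethoxy-5-methylphenyl)propan-2-ol | COc1c(C(C)(C)O)c(OC)c(C)cc1OC | intermediate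
4 | 3-(2-hydroxypropan-2-yl)-2-methoxy-5-methyl-1,4-benzoquinone | COC1=C(C(C)(C)O)C(=O)C(C)=CC1=O | intermediate
5 | 2-methoxy-5-methyl-3-[2-(triethylsilyloxy)propan-2-yl]-1,4-benzoquinone | CC[Si](CC)(CC)OC(C)(C)C1=C(OC)C(=O)C=C(C)C1=O | intermediate
6 | tetrahydro-4H-thiopyran-4-one | O=C1CCSCC1 | starting material
7 | 2-chlorotetrahydro-4H-thiopyran-4-one | O=C1CCSC(Cl)C1 | intermediate (not isolated)
8 | 2,3-dihydro-4H-thiopyran-4-one | O=C1C=CSCC1 | intermediate
9 | 4-(tert-butyldimethylsilyloxy)-2H-thiopyran | CC(C)(C)[Si](C)(C)OC1=CCSC=C1 | intermediate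
10 | endo cycloadduct: thia-bridged (C15H2–S–C1, β) cis-fused enedione, C2=C3 tert-butyldimethylsilyl enol ether, C14 and C10–H β | CC[Si](CC)(CC)OC(C)(C)C1=C(OC)C(=O)[C@H]2[C@@H]3SC[C@@H](C(O[Si](C)(C)C(C)(C)C)=C3)[C@@]2(C)C1=O | intermediate
11 | C3 ethylene ketal of the thia-bridged enedione | CC[Si](CC)(CC)OC(C)(C)C1=C(OC)C(=O)[C@H]2[C@@H]3SC[C@@H](C4(C3)OCCO4)[C@@]2(C)C1=O | intermediate
12 | 8-methoxy-11-(triethylsilyloxy)eremophil-7-ene-6,9-dione 3-ethylene ketal (4β,5β-dimethyl, 10β-H) | CC[Si](CC)(CC)OC(C)(C)C1=C(OC)C(=O)[C@H]2CCC3(OCCO3)[C@H](C)[C@@]2(C)C1=O | intermediate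
13 | potassium C9 enolate of 12 (C9=C10) | CC[Si](CC)(CC)OC(C)(C)C1=C(OC)C(O[K])=C2CCC3(OCCO3)[C@H](C)[C@@]2(C)C1=O | intermediate (not isolated)
14 | 8-methoxy-6-oxo-11-(triethylsilyloxy)eremophila-7,9-dien-9-yl trifluoromethanesulfonate 3-ethylene ketal | CC[Si](CC)(CC)OC(C)(C)C1=C(OC)C(OS(=O)(=O)C(F)(F)F)=C2CCC3(OCCO3)[C@H](C)[C@@]2(C)C1=O | intermediate
15 | 8-methoxy-11-(triethylsilyloxy)eremophila-7,9-dien-6-one 3-ethylene ketal | CC[Si](CC)(CC)OC(C)(C)C1=C(OC)C=C2CCC3(OCCO3)[C@H](C)[C@@]2(C)C1=O | intermediate
16 | 8-methoxy-11-(triethylsilyloxy)eremophila-7,9-dien-6-ol 3-ethylene ketal (either C6 epimer) | CC[Si](CC)(CC)OC(C)(C)C1=C(OC)C=C2CCC3(OCCO3)[C@H](C)[C@@]2(C)C1O | intermediate (not isolated)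
17 | 11-(triethylsilyloxy)eremophila-6,9-dien-8-one 3-ethylene ketal | CC[Si](CC)(CC)OC(C)(C)C1=C[C@]2(C)[C@@H](C)C3(OCCO3)CCC2=CC1=O | intermediate (not isolated)
18 | (4R,5R)-11-hydroxyeremophila-6,9-diene-3,8-dione | O=C1CCC2=CC(=O)C(C(C)(C)O)=C[C@]2(C)[C@H]1C | intermediate
19 | (3S,4R,5R)-3,11-dihydroxyeremophila-6,9-dien-8-one (3β-OH) | O[C@H]1CCC2=CC(=O)C(C(C)(C)O)=C[C@]2(C)[C@H]1C | intermediate
20 | prop-2-yn-1-ol | C#CCO | starting material
21 | bromomagnesium (Z)-3-(bromomagnesio)-2-methylprop-2-en-1-olate | Br[Mg]/C=C(/C)CO[Mg]Br | intermediate (not isolated)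
22 | (Z)-3-iodo-2-methylprop-2-en-1-ol | I/C=C(/C)CO | intermediate
23 | (Z)-3-iodo-2-methylprop-2-enoic acid | I/C=C(/C)C(=O)O | intermediate
24 | (Z)-2-methyl-3-(methylsulfanyl)prop-2-enoic acid | CS/C=C(/C)C(=O)O | intermediate
25 | (3R,4R,5R)-11-hydroxy-8-oxoeremophila-6,9-dien-3-yl (Z)-2-methyl-3-(methylsulfanyl)prop-2-enoate | CS/C=C(/C)C(=O)O[C@@H]1CCC2=CC(=O)C(C(C)(C)O)=C[C@]2(C)[C@H]1C | target

## Step count and risks

Total step count: 16. Longest linear sequence: 11 steps (1, 2, 3, 6, 7, 8, 9, 10, 11, 12, 16).

Steps most likely to fail: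

Step 6. The process at risk is facial discrimination and turnover: the ring sulfide or a silyl ether oxygen may bind titanium, so that a slow background reaction with poor enantioselectivity takes over. Fallback: setting out from 5 and 9, the cycloaddition is run without chiral catalyst (toluene, 60 °C). This should give 10 together with its mirror image ent-10 F1. The two are separated by preparative chromatography on a chiral polysaccharide phase, and the route is rejoined at 10.

Step 11. The process at risk is competing ionisation at the tertiary silyloxy-bearing carbon, or premature loss of the silyl group, under the acidic work-up; this would divert the methoxy-stabilised cation away from the dienone. Fallback: setting out from 15, the i-Bu2AlH reduction is worked up under neutral conditions and 16 is isolated. MsCl and Et3N at −20 °C give the secondary allylic mesylate F2, which should ionise with enol-ether assistance without Brønsted acid, and buffered hydrolysis (NaHCO3, THF/H2O) gives 17. The dioxolane (PPTS, wet acetone) and the silyl ether (HF·pyridine) are then removed in separate operations, and the route is rejoined at 18.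

Step 16. The process at risk is elimination across C2–C3 or C3–C4 (anti-periplanar axial hydrogens) or sluggish substitution at the hindered axial center with a weakly acidic carboxylic acid. Fallback: setting out from 19, Mitsunobu inversion with the more acidic 4-nitrobenzoic acid gives the inverted 3α 4-nitrobenzoate F3. Methanolysis (K2CO3, MeOH) gives the equatorial alcohol (3R,4R,5R)-3,11-dihydroxyeremophila-6,9-dien-8-one F4, and Steglich esterification (DCC, DMAP) with 24 proceeds with retention, rejoining the route at 25.

Further compounds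
F1 | step 6 | ent-10 (mirror image of the endo cycloadduct) | CC[Si](CC)(CC)OC(C)(C)C1=C(OC)C(=O)[C@@H]2[C@H]3SC[C@H](C(O[Si](C)(C)C(C)(C)C)=C3)[C@]2(C)C1=O
F2 | step 11 | C6 methanesulfonate of 16 | CC[Si](CC)(CC)OC(C)(C)C1=C(OC)C=C2CCC3(OCCO3)[C@H](C)[C@@]2(C)C1OS(C)(=O)=O
F3 | step 16 | (3R,4R,5R)-11-hydroxy-8-oxoeremophila-6,9-dien-3-yl 4-nitrobenzoate | O=C(O[C@@H]1CCC2=CC(=O)C(C(C)(C)O)=C[C@]2(C)[C@H]1C)c1ccc([N+](=O)[O-])cc1
F4 | step 16 | (3R,4R,5R)-3,11-dihydroxyeremophila-6,9-dien-8-one | O[C@@H]1CCC2=CC(=O)C(C(C)(C)O)=C[C@]2(C)[C@H]1C
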